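**Retrosynthetic overview**
- The ring B acid is unveiled last, by palladium-mediated removal of an allyl ester from the allyl ester of the target.
- Both aryl–CHO bonds are cut together. Rings A and B are the same 2,4-dihydroxybenzoate (orsellinate) unit, each with its formyl carbon on C3, the carbon between the C2 and C4 hydroxyls. One twofold Rieche formylation of the unformylated bis-orsellinate benzyl ester can therefore make both bonds.
- The central benzylic ester C(=O)O–CH2 is cut to the carboxylate of orsellinic acid and allyl 2,4-diacetoxy-6-(bromomethyl)benzoate. The bromide comes from allyl orsellinate by acetylation and Wohl–Ziegler bromination.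
- No ring is formed in the route; both benzene rings come intact from orsellinic acid.

Key step: step 6

Remark: ring A is the methyl-bearing ring and ring B the ring that ends as the free acid; positions are counted from the carboxyl-bearing carbon (C1) of each ring; the target has no stereocentre. Orsellinic acid is taken as purchasable, and its phenols are left free in the coupling (step 4).

**Step 1**
Reactants: 1 orsellinic acid; 2 allyl bromide
Product: 3 allyl orsellinate (allyl 2,4-dihydroxy-6-methylbenzoate)
Conditions: KHCO3 (1.2 equiv), DMF, rt
Reagents that add atoms: none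
Why: KHCO3 ionises only the carboxylic acid while the phenols stay protonated, so SN2 alkylation of the carboxylate with allyl bromide should give the ester without O-allylation and at a temperature at which the acid does not decarboxylate.

**Step 2**
Reactants: 3 allyl orsellinate
Product: 4 allyl 2,4-diacetoxy-6-methylbenzoate
Conditions: Ac2O, pyridine, DMAP (cat.), CH2Cl2, 0 °C → rt
Reagents that add atoms: acetic anhydride, CC(=O)OC(C)=O
Why: DMAP-catalysed acylation caps both phenols, including the hydrogen-bonded C2 hydroxyl, which deactivates the ring against nuclear bromination in the next step.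

**Step 3**
Reactants: 4 allyl 2,4-diacetoxy-6-methylbenzoate
Product: 5 allyl 2,4-diacetoxy-6-(bromomethyl)benzoate
Conditions: NBS (1.05 equiv), AIBN (cat.), PhCF3, 80 °C
Reagents that add atoms: N-bromosuccinimide, O=C1CCC(=O)N1Br
Why: In this Wohl–Ziegler bromination the bromine atom abstracts a benzylic hydrogen of the C6 methyl, the acetoxy groups suppress ring bromination, and the allyl ester should survive because its OCH2 hydrogens are polarity-mismatched for the electrophilic bromine atom and the low stationary Br2 concentration disfavours addition to the electron-poor alkene.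

**Step 4**
Reactants: 5 allyl 2,4-diacetoxy-6-(bromomethyl)benzoate; 1 orsellinic acid
Product: 6 allyl 2,4-diacetoxy-6-[(2,4-dihydroxy-6-methylbenzoyl)oxymethyl]benzoate
Conditions: KHCO3 (1.2 equiv), DMF, 0 °C → rt
Reagents that add atoms: none
Why: SN2 displacement of the benzylic bromide by the potassium carboxylate of 1 relies on the same bicarbonate-controlled chemoselectivity as step 1, and any acetyl shuffling between phenols is harmless because all acetates are removed next.

**Step 5**
Reactants: 6 allyl 2,4-diacetoxy-6-[(2,4-dihydroxy-6-methylbenzoyl)oxymethyl]benzoate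
Product: 7 allyl 2,4-dihydroxy-6-[(2,4-dihydroxy-6-methylbenzoyl)oxymethyl]benzoate
Conditions: pyrrolidine (5 equiv), MeCN, 0 °C → rt; then 1 M HCl wash
Reagents that add atoms: none
Why: Aminolysis of aryl acetates is fast because phenoxide is a good leaving group, whereas the allyl ester and the benzylic ester are hindered 2,6-disubstituted benzoates that should not react with the amine at this temperature.

**Step 6**
Reactants: 7 allyl 2,4-dihydroxy-6-[(2,4-dihydroxy-6-methylbenzoyl)oxymethyl]benzoate; 8 dichloromethyl methyl ether
Product: 10 allyl barbatolate (allyl 3-formyl-6-[(3-formyl-2,4-dihydroxy-6-methylbenzoyl)oxymethyl]-2,4-dihydroxybenzoate), via bis(chloro ether) 9 (not isolated)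
Conditions: TiCl4 (8 equiv), 8 (3 equiv), CH2Cl2, −10 °C → rt; then ice-cold 1 M HCl
Reagents that add atoms: water, O
Why: TiCl4 turns the phenols into aryloxytitanium species and ionises 8 to the chloro(methoxy)methyl cation, which substitutes C3 of each ring by electrophilic aromatic substitution (Rieche formylation, known for orsellinate esters) to give the bis(chloro ether) 9, hydrolysed to the dialdehyde on acidic work-up. No ring is closed and no stereocentre remains, since the two CH(Cl)OMe centres of 9 are lost on hydrolysis. The selectivity needed is C3 over C5 in both rings: C3 is ortho to both oxygens, so the electrophile can be delivered from titanium held on O2 (chelated with the ester carbonyl) or on O4, whereas C5 is reached only from O4 and is flanked by the C6 methyl in ring A or the bulkier C6 acyloxymethyl group in ring B. The CO2–CH2 link insulates the rings electronically, so the first formylation should not slow the second, while each new formyl group deactivates its own ring against a second substitution. The benzylic C–O bond is meta to both hydroxyls of ring B and ortho to an ester, which should keep it from ionising under the Lewis acid, and the electron-poor allyl alkene should not compete with a resorcinol ring for the cation.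

**Step 7**
Reactants: 10 allyl barbatolate
Product: 11 barbatolic acid
Conditions: Pd(PPh3)4 (5 mol %), 4-MeC6H4SO2H (1.3 equiv), THF, rt, Ar
Reagents that add atoms: none
Why: In this Tsuji–Trost-type deallylation zerovalent palladium ionises the allyl ester to a π-allylpalladium carboxylate and the sulfinate captures the allyl group irreversibly as the sulfone, under amine-free, weakly acidic conditions that should spare the aldehydes, phenols and benzylic ester and keep the product acid protonated so that it does not lactonise.

**Compound list**
1 | orsellinic acid (2,4-dihydroxy-6-methylbenzoic acid) | Cc1cc(O)cc(O)c1C(=O)O | starting material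
2 | allyl bromide | C=CCBr | starting material
3 | allyl orsellinate (allyl 2,4-dihydroxy-6-methylbenzoate) | Cc1cc(O)cc(O)c1C(=O)OCC=C | intermediate
4 | allyl 2,4-diacetoxy-6-methylbenzoate | Cc1cc(OC(C)=O)cc(OC(C)=O)c1C(=O)OCC=C | intermediate
5 | allyl 2,4-diacetoxy-6-(bromomethyl)benzoate | BrCc1cc(OC(C)=O)cc(OC(C)=O)c1C(=O)OCC=C | intermediate
6 | allyl 2,4-diacetoxy-6-[(2,4-dihydroxy-6-methylbenzoyl)oxymethyl]benzoate | Cc1cc(O)cc(O)c1C(=O)OCc1cc(OC(C)=O)cc(OC(C)=O)c1C(=O)OCC=C | intermediate
7 | allyl 2,4-dihydroxy-6-[(2,4-dihydroxy-6-methylbenzoyl)oxymethyl]benzoate | Cc1cc(O)cc(O)c1C(=O)OCc1cc(O)cc(O)c1C(=O)OCC=C | intermediate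
8 | dichloromethyl methyl ether | COC(Cl)Cl | starting material
9 | bis(chloro ether): allyl 3-[chloro(methoxy)methyl]-6-[({3-[chloro(methoxy)methyl]-2,4-dihydroxy-6-methylbenzoyl}oxy)methyl]-2,4-dihydroxybenzoate (transient, diastereomer mixture, not isolated) | Cc1cc(O)c(C(Cl)OC)c(O)c1C(=O)OCc1cc(O)c(C(Cl)OC)c(O)c1C(=O)OCC=C | intermediate
10 | allyl barbatolate | Cc1cc(O)c(C=O)c(O)c1C(=O)OCc1cc(O)c(C=O)c(O)c1C(=O)OCC=C | intermediate
11 | barbatolic acid | Cc1cc(O)c(C=O)c(O)c1C(=O)OCc1cc(O)c(C=O)c(O)c1C(=O)O | target

**Total step count:** 7
**Longest linear sequence:** 7 steps (1 → 3 → 4 → 5 → 6 → 7 → 10 → 11)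

**Steps most likely to fail**

1. Step 6 (key step). The electrophile may attack C5 instead of C3 in one or both rings, giving isomeric dialdehydes that are hard to separate at the dimer stage. The second formylation may also stall, or the Lewis acid may ionise the benzylic ester. Fallback, from 3 and 5, back at 10: the ring A aldehyde would be installed on the monomer, where a C5 isomer can be removed from a small ester, leaving one late formylation. Allyl orsellinate 3 would be treated with 8 and TiCl4 in CH2Cl2 to give, through the chloro ether F1 (not isolated), allyl haematommate F2. Pd(PPh3)4 with 4-MeC6H4SO2H would release haematommic acid F3. Its potassium carboxylate (KHCO3, DMF) would be alkylated with bromide 5 to the diacetate F4. Amine-free methanolysis of the acetates (NaHCO3, MeOH, rt) would give the monoaldehyde tetraphenol F5. A single Rieche formylation, confined to ring B because ring A is deactivated by its own formyl group, would then lead through the chloro ether F6 (not isolated) to 10.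

2. Step 3. The bromine atom may add to the allyl alkene or abstract its OCH2 hydrogen, the methyl group may be brominated twice, or the product may lactonise with loss of allyl bromide on prolonged heating. Fallback, from 4, back at 6: the alkene would be masked before the radical step. Br2 in CH2Cl2 at 0 °C would convert 4 into the racemic 2,3-dibromopropyl ester F7. NBS and AIBN would then brominate the methyl group to give the tribromide F8. KHCO3 in DMF with 1 would alkylate the carboxylate at the benzylic bromide, which is much more reactive than the two alkyl bromides, to give the ester F9. Zn dust in THF with a little AcOH would eliminate the vicinal dibromide and regenerate the allyl ester, giving 6.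

3. Step 4. A phenolic oxygen of 1 may be alkylated in competition with the carboxylate, acetyl groups may migrate, or the bromide may cyclise before it is intercepted. Fallback, from 1 and 5, back at 7: the nucleophile would be used with its phenols capped. Ac2O and pyridine followed by aqueous work-up would convert 1 into 2,4-diacetoxy-6-methylbenzoic acid F10. Its cesium salt (Cs2CO3, DMF) would be alkylated with 5 to the tetraacetate F11. Pyrrolidine in MeCN would remove all four acetates to give 7.

**Further compounds**
F1 | step 6 | allyl 3-[chloro(methoxy)methyl]-2,4-dihydroxy-6-methylbenzoate (not isolated) | Cc1cc(O)c(C(Cl)OC)c(O)c1C(=O)OCC=C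
F2 | step 6 | allyl haematommate (allyl 3-formyl-2,4-dihydroxy-6-methylbenzoate) | Cc1cc(O)c(C=O)c(O)c1C(=O)OCC=C
F3 | step 6 | haematommic acid (3-formyl-2,4-dihydroxy-6-methylbenzoic acid) | Cc1cc(O)c(C=O)c(O)c1C(=O)O
F4 | step 6 | allyl 2,4-diacetoxy-6-[(3-formyl-2,4-dihydroxy-6-methylbenzoyl)oxymethyl]benzoate | Cc1cc(O)c(C=O)c(O)c1C(=O)OCc1cc(OC(C)=O)cc(OC(C)=O)c1C(=O)OCC=C
F5 | step 6 | allyl 6-[(3-formyl-2,4-dihydroxy-6-methylbenzoyl)oxymethyl]-2,4-dihydroxybenzoate | Cc1cc(O)c(C=O)c(O)c1C(=O)OCc1cc(O)cc(O)c1C(=O)OCC=C
F6 | step 6 | allyl 3-[chloro(methoxy)methyl]-6-[(3-formyl-2,4-dihydroxy-6-methylbenzoyl)oxymethyl]-2,4-dihydroxybenzoate (not isolated) | Cc1cc(O)c(C=O)c(O)c1C(=O)OCc1cc(O)c(C(Cl)OC)c(O)c1C(=O)OCC=C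
F7 | step 3 | 2,3-dibromopropyl 2,4-diacetoxy-6-methylbenzoate (racemic) | Cc1cc(OC(C)=O)cc(OC(C)=O)c1C(=O)OCC(Br)CBr
F8 | step 3 | 2,3-dibromopropyl 2,4-diacetoxy-6-(bromomethyl)benzoate (racemic) | BrCc1cc(OC(C)=O)cc(OC(C)=O)c1C(=O)OCC(Br)CBr
F9 | step 3 | 2,3-dibromopropyl 2,4-diacetoxy-6-[(2,4-dihydroxy-6-methylbenzoyl)oxymethyl]benzoate (racemic) | Cc1cc(O)cc(O)c1C(=O)OCc1cc(OC(C)=O)cc(OC(C)=O)c1C(=O)OCC(Br)CBr
F10 | step 4 | 2,4-diacetoxy-6-methylbenzoic acid | Cc1cc(OC(C)=O)cc(OC(C)=O)c1C(=O)O
F11 | step 4 | allyl 2,4-diacetoxy-6-[(2,4-diacetoxy-6-methylbenzoyl)oxymethyl]benzoate | Cc1cc(OC(C)=O)cc(OC(C)=O)c1C(=O)OCc1cc(OC(C)=O)cc(OC(C)=O)c1C(=O)OCC=C
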